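**Retrosynthetic overview**

- Target 17 is two 7-methoxy-2,2-dimethyl-2H-chromen-6-yl units joined by Ca=Cb–Cc(CH3): ring A sits on the alkene carbon Ca, ring B on the S-configured benzylic carbon Cc.
- Feature used: in chromene B, O7 is ortho to C6 and C6 carries Cc, so O7–C7–C6–Cc–Cb–Ca can be folded into a six-membered 4-methylchroman-2-ol ring with Ca as the lactol carbon.
- Ca=Cb comes from dehydration of a benzylic carbinol; the C6(ring A)–Ca bond from aryl Grignard 13 and lactol 8; the O7 methyl ether from phenol methylation after ring opening.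
- Lactol 8 comes from 2,2-dimethyl-2H-chromen-7-ol 4 and (E)-but-2-enal 5 by amine-catalysed Friedel–Crafts conjugate addition with hemiacetal closure (bonds C6–Cc and O7–Ca, stereocentre Cc).
- Ring order: pyran ring of chromene B (step 1), temporary lactol ring (step 2), pyran ring of chromene A in a side branch (step 3); the lactol ring is opened again in step 4.

Key step: step 2

Assumption: the sense of induction is taken from the accepted shielding model for diarylprolinol silyl ether iminium ions (s-trans E-iminium, arene entering opposite the CPh2OSiMe3 group), which calls for the (R)-amine, C[Si](C)(C)OC(c1ccccc1)(c1ccccc1)[C@H]1CCCN1, to reach 4S; both antipodes are commercial, so the other would be used if the sense proved opposite.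

**Route**

Step 1
Reactants: 1 resorcinol; 2 3-methylbut-2-enal
Product: 4 2,2-dimethyl-2H-chromen-7-ol, via quinone methide 3 (not isolated)
Conditions: 1 (2 equiv), ethylenediammonium diacetate (10 mol %), xylene, 140 °C
Reagents that add atoms: none
Why: Knoevenagel-type condensation at C4 of resorcinol gives the o-quinone methide 3, which closes by oxa-6π electrocyclisation; excess resorcinol should suppress a second annulation, and the 5-hydroxy isomer from attack at C2 is removed by chromatography.

Step 2
Reactants: 4 2,2-dimethyl-2H-chromen-7-ol; 5 (E)-but-2-enal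
Product: 8 (4S)-4,8,8-trimethyl-3,4-dihydro-2H,8H-pyrano[3,2-g]chromen-2-ol (mixture at C2), via iminium benzoate 6 (not isolated), via hydroxy aldehyde 7 (not isolated)
Conditions: (R)-2-[diphenyl(trimethylsilyloxy)methyl]pyrrolidine (20 mol %), PhCO2H (20 mol %), 5 (2 equiv), toluene, 0 °C to rt
Reagents that add atoms: none
Why: The amine and benzoic acid convert 5 into the s-trans E-iminium benzoate 6; C6 of phenol 4, which is ortho to O7–H and para to O1 (the activation pattern of sesamol), adds to its β-carbon, and rearomatisation followed by hydrolysis of the enamine releases aldehyde 7 and the catalyst. The closest known reaction type is the secondary-amine-catalysed Friedel–Crafts alkylation/hemiacetalisation of naphthols and electron-rich phenols with enals. The ring is closed when O7–H adds to the aldehyde carbon Ca in a 6-exo-trig hemiacetalisation, which also removes the aldehyde from further iminium or enamine chemistry and from retro-addition. The stereocentre Cc is controlled by the catalyst: the CPh2OSiMe3 group of the (R)-amine covers the Re face of Cβ (Cα > CH3 > H), so the arene enters on the Si face and gives 4S. The step needs attack through C6 rather than C8 or O7, secured because C8 is wedged between O1 and O7 and because O-addition is reversible whereas C-addition is locked as the lactol; the C3=C4 alkene of the pyran ring should tolerate the weak acid.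

Step 3
Reactants: 9 4-bromo-3-methoxyphenol; 2 3-methylbut-2-enal
Product: 12 6-bromo-7-methoxy-2,2-dimethyl-2H-chromene, via benzodioxaborin 10 (not isolated), via quinone methide 11 (not isolated)
Conditions: 2 (1.5 equiv), PhB(OH)2 (1 equiv), AcOH, toluene, reflux (Dean–Stark)
Reagents that add atoms: none
Why: Phenylboronic acid-templated ortho-hydroxyalkylation gives dioxaborin 10, which fragments on heating to o-quinone methide 11 and closes by oxa-6π electrocyclisation; the phenol reacts at C6 (para to OCH3) rather than at the crowded C2, which places Br at C6 and OCH3 at C7 of the chromene.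

Step 4
Reactants: 12 6-bromo-7-methoxy-2,2-dimethyl-2H-chromene; 8 (4S)-4,8,8-trimethyl-3,4-dihydro-2H,8H-pyrano[3,2-g]chromen-2-ol
Product: 14 6-[(2S)-4-hydroxy-4-(7-methoxy-2,2-dimethyl-2H-chromen-6-yl)butan-2-yl]-2,2-dimethyl-2H-chromen-7-ol (mixture at the carbinol carbon), via aryl Grignard reagent 13 (not isolated)
Conditions: 12 (2.5 equiv), Mg, I2 (cat.), THF, 50 °C; then 8, THF, 0 °C to rt; pH 7 aqueous buffer
Reagents that add atoms: none
Why: Grignard addition to a lactol: one equivalent of 13 deprotonates 8, the magnesium lactolate opens to the magnesium phenoxide of aldehyde 7 and a second equivalent adds to Ca; the carbinol centre forms as a mixture, which is of no consequence because it becomes sp2 in step 6, and Cc is not touched.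

Step 5
Reactants: 14 6-[(2S)-4-hydroxy-4-(7-methoxy-2,2-dimethyl-2H-chromen-6-yl)butan-2-yl]-2,2-dimethyl-2H-chromen-7-ol
Product: 15 (3S)-1,3-bis(7-methoxy-2,2-dimethyl-2H-chromen-6-yl)butan-1-ol (mixture at C1)
Conditions: MeI, K2CO3, acetone, 50 °C
Reagents that add atoms: methyl iodide, CI
Why: Williamson ether synthesis: K2CO3 ionises only the phenol, so O7 is methylated while the secondary benzylic alcohol stays free.

Step 6
Reactants: 15 (3S)-1,3-bis(7-methoxy-2,2-dimethyl-2H-chromen-6-yl)butan-1-ol
Product: 17 6,6'-[(1E,3S)-but-1-ene-1,3-diyl]bis(7-methoxy-2,2-dimethyl-2H-chromene), via sulfamate ester 16 (not isolated)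
Conditions: Burgess reagent (MeO2CN(−)SO2N(+)Et3, 2 equiv), toluene, 50 °C
Reagents that add atoms: none
Why: Burgess dehydration, a thermal syn-elimination through sulfamate 16: only Cb has β-hydrogens, so Ca=Cb is the only possible alkene, both carbinol epimers have a syn hydrogen leading to the conjugated E isomer, and the neutral conditions should leave the stereocentre Cc (now allylic and benzylic) and both chromene rings alone.

**Compound list**

1 | resorcinol (benzene-1,3-diol) | Oc1cccc(O)c1 | starting material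
2 | 3-methylbut-2-enal | CC(C)=CC=O | starting material
3 | (6Z)-3-hydroxy-6-(3-methylbut-2-en-1-ylidene)cyclohexa-2,4-dien-1-one (o-quinone methide, not isolated) | O=C1C=C(O)C=C/C1=C/C=C(C)C | intermediate
4 | 2,2-dimethyl-2H-chromen-7-ol | CC1(C)C=Cc2ccc(O)cc2O1 | intermediate
5 | (E)-but-2-enal | C/C=C/C=O | starting material
6 | (2R)-1-[(1E,2E)-but-2-en-1-ylidene]-2-[diphenyl(trimethylsilyloxy)methyl]pyrrolidin-1-ium benzoate (not isolated) | C/C=C/C=[N+]1/[C@@H](C(c2ccccc2)(c2ccccc2)O[Si](C)(C)C)CCC1.[O-]C(=O)c1ccccc1 | intermediate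
7 | (3S)-3-(7-hydroxy-2,2-dimethyl-2H-chromen-6-yl)butanal (open form of 8, not isolated) | O=CC[C@H](C)c1cc2C=CC(C)(C)Oc2cc1O | intermediate
8 | (4S)-4,8,8-trimethyl-3,4-dihydro-2H,8H-pyrano[3,2-g]chromen-2-ol (both C2 epimers) | OC1C[C@H](C)c2cc3C=CC(C)(C)Oc3cc2O1 | intermediate
9 | 4-bromo-3-methoxyphenol | COc1cc(O)ccc1Br | starting material
10 | 6-bromo-7-methoxy-4-(2-methylprop-1-en-1-yl)-2-phenyl-4H-1,3,2-benzodioxaborinine (not isolated) | COc1cc2OB(c3ccccc3)OC(C=C(C)C)c2cc1Br | intermediate
11 | (6Z)-4-bromo-3-methoxy-6-(3-methylbut-2-en-1-ylidene)cyclohexa-2,4-dien-1-one (o-quinone methide, not isolated) | O=C1C=C(OC)C(Br)=C/C1=C/C=C(C)C | intermediate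
12 | 6-bromo-7-methoxy-2,2-dimethyl-2H-chromene | COc1cc2OC(C)(C)C=Cc2cc1Br | intermediate
13 | (7-methoxy-2,2-dimethyl-2H-chromen-6-yl)magnesium bromide (not isolated) | COc1cc2OC(C)(C)C=Cc2cc1[Mg]Br | intermediate
14 | 6-[(2S)-4-hydroxy-4-(7-methoxy-2,2-dimethyl-2H-chromen-6-yl)butan-2-yl]-2,2-dimethyl-2H-chromen-7-ol (both carbinol epimers) | COc1cc2OC(C)(C)C=Cc2cc1C(O)C[C@H](C)c1cc2C=CC(C)(C)Oc2cc1O | intermediate
15 | (3S)-1,3-bis(7-methoxy-2,2-dimethyl-2H-chromen-6-yl)butan-1-ol (both C1 epimers) | COc1cc2OC(C)(C)C=Cc2cc1C(O)C[C@H](C)c1cc2C=CC(C)(C)Oc2cc1OC | intermediate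
16 | (3S)-1,3-bis(7-methoxy-2,2-dimethyl-2H-chromen-6-yl)butyl N-(methoxycarbonyl)sulfamate, triethylammonium salt (not isolated) | COC(=O)[N-]S(=O)(=O)OC(C[C@H](C)c1cc2C=CC(C)(C)Oc2cc1OC)c1cc2C=CC(C)(C)Oc2cc1OC.CC[NH+](CC)CC | intermediate
17 | 6,6'-[(1E,3S)-but-1-ene-1,3-diyl]bis(7-methoxy-2,2-dimethyl-2H-chromene) | COc1cc2c(cc1/C=C/[C@H](C)c1cc3c(cc1OC)OC(C)(C)C=C3)C=CC(C)(C)O2 | target

**Step count and risks**

Total step count: 6. Longest linear sequence: 5 (steps 1, 2, 4, 5, 6); step 3 is a one-step side branch.

Steps most likely to fail: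

Step 2. The arylation may be slow for a phenol activated by only one ring oxygen besides its hydroxyl, so that enal self-condensation or an unselective acid-catalysed background addition lowers conversion and enantiomeric purity. The fallback sets out from 12 and comes back at 15. Grignard reagent 13, made from 12, is borylated with B(OMe)3 (THF, −78 °C to rt, aqueous NH4Cl) to (7-methoxy-2,2-dimethyl-2H-chromen-6-yl)boronic acid F1. Rh-catalysed asymmetric 1,4-addition of F1 to propan-2-yl (E)-but-2-enoate, C/C=C/C(=O)OC(C)C [Rh(acac)(C2H4)2, the BINAP antipode that places the aryl group on the Cβ face leading to 3S, dioxane/H2O, 100 °C] should give propan-2-yl (3S)-3-(7-methoxy-2,2-dimethyl-2H-chromen-6-yl)butanoate F2. Reduction with i-Bu2AlH (CH2Cl2, −78 °C) should give (3S)-3-(7-methoxy-2,2-dimethyl-2H-chromen-6-yl)butanal F3, and addition of 13 (THF, 0 °C) gives 15. Ring B then carries its methyl ether from the start, and steps 4 and 5 fall away.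

Step 4. Opening of the magnesium lactolate may be slow, so that 13 is lost by protonation or by enolisation of the aldehyde; during work-up the free phenol O7 may also capture the easily ionised carbinol carbon Ca and close a 2-arylchroman ring. The fallback sets out from 8 and comes back at 15. NaBH4 (MeOH, 0 °C) reduces the open form of 8 to 6-[(2S)-4-hydroxybutan-2-yl]-2,2-dimethyl-2H-chromen-7-ol F4. MeI/K2CO3 (acetone) methylates the phenol to (3S)-3-(7-methoxy-2,2-dimethyl-2H-chromen-6-yl)butan-1-ol F5. Dess–Martin periodinane (NaHCO3, CH2Cl2) gives (3S)-3-(7-methoxy-2,2-dimethyl-2H-chromen-6-yl)butanal F3, to which 13 (1.3 equiv, THF, 0 °C) adds to give 15.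

Step 6. Sulfamate 16 may ionise to a benzylic cation stabilised by the ortho and para oxygens of ring A, followed by Friedel–Crafts closure onto C5 of ring B, migration of the alkene towards ring B with loss of the stereocentre, or formation of a mixture of alkene isomers. The fallback sets out from 15 and comes back at 17. Dess–Martin periodinane (NaHCO3, CH2Cl2) oxidises 15 to (3S)-1,3-bis(7-methoxy-2,2-dimethyl-2H-chromen-6-yl)butan-1-one F6. KN(SiMe3)2 and PhNTf2 (THF, −78 °C) trap the Z-enolate as (1Z,3S)-1,3-bis(7-methoxy-2,2-dimethyl-2H-chromen-6-yl)but-1-en-1-yl trifluoromethanesulfonate F7, in which ring A is already trans to Cc. Reduction of the C–OTf bond with retention [Pd(OAc)2, PPh3, Bu3N, HCO2H, DMF, 60 °C] should give 17 without a cation at Ca.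

**Further compounds**

F1 | step 2 | (7-methoxy-2,2-dimethyl-2H-chromen-6-yl)boronic acid | COc1cc2OC(C)(C)C=Cc2cc1B(O)O
F2 | step 2 | propan-2-yl (3S)-3-(7-methoxy-2,2-dimethyl-2H-chromen-6-yl)butanoate | CC(C)OC(=O)C[C@H](C)c1cc2C=CC(C)(C)Oc2cc1OC
F3 | step 2 | (3S)-3-(7-methoxy-2,2-dimethyl-2H-chromen-6-yl)butanal | O=CC[C@H](C)c1cc2C=CC(C)(C)Oc2cc1OC
F4 | step 4 | 6-[(2S)-4-hydroxybutan-2-yl]-2,2-dimethyl-2H-chromen-7-ol | OCC[C@H](C)c1cc2C=CC(C)(C)Oc2cc1O
F5 | step 4 | (3S)-3-(7-methoxy-2,2-dimethyl-2H-chromen-6-yl)butan-1-ol | OCC[C@H](C)c1cc2C=CC(C)(C)Oc2cc1OC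
F6 | step 6 | (3S)-1,3-bis(7-methoxy-2,2-dimethyl-2H-chromen-6-yl)butan-1-one | COc1cc2OC(C)(C)C=Cc2cc1C(=O)C[C@H](C)c1cc2C=CC(C)(C)Oc2cc1OC
F7 | step 6 | (1Z,3S)-1,3-bis(7-methoxy-2,2-dimethyl-2H-chromen-6-yl)but-1-en-1-yl trifluoromethanesulfonate | COc1cc2OC(C)(C)C=Cc2cc1/C(OS(=O)(=O)C(F)(F)F)=C/[C@H](C)c1cc2C=CC(C)(C)Oc2cc1OC
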